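## The problem

Locants: the diterpenoid chain runs from C1' (the CH2 on the quinone) to C16' (the terminal =CH2), and the lactone ring consists of the ring oxygen, the carboxyl carbon, C11', C12', C13' and C14'. The molecule is a linear chain with one ring at each end and no ring fusion. The task is therefore chain building, with three trisubstituted alkenes in 1,5-relationship that must each have a single geometry. C2'=C3' and C6'=C7' are ordinary E-isoprenoid alkenes and can be bought in a geranyl unit. C10'=C11' cannot be bought: its "methyl" is the lactone carboxyl carbon and C9' stands cis to that C=O (Z), the less stable geometry of an α-alkylidene lactone, so it needs kinetic control and must be kept from reversible conjugate addition. C14' (R) is the only stereocentre, nothing in the molecule can control it, and as a secondary allylic acyloxy carbon it is at risk from ionising acid, zerovalent palladium, cuprates (SN2') and lactone enolates. The 2,6-dialkyl-1,4-benzoquinone tolerates no hydride, carbanion, amine or base and must come last. The enabling feature lies in the lactone ring: the sequence C14'–C13'–C12'–C11'=C10' places the exocyclic alkene γ,δ to the oxygen-bearing carbon. With C14' read as a ketone this is the retron of a Claisen rearrangement. The carboxyl carbon on C11' makes the required allylic alcohol a Morita–Baylis–Hillman adduct of an acrylate, and the isopropenyl group on C14' is exactly what a 2-alkoxy-3-methylbutadiene delivers.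

## Retrosynthesis

**Quinone last (25 ⇒ 24).** The two quinone C=O groups are traced to the two aryl–OCH3 groups of hydroquinone dimethyl ether 24, and no C–C bond is cut. Compared with carrying a quinone, hydroquinone or phenol, the dimethyl ether is inert to organolithiums, amines, boranes and heat, and costs one step at the end. The forward reaction must oxidise the arene beside four alkenes and an allylic lactone, which the gap in oxidation potential allows.

**Lactone and stereocentre (24 ⇒ 23 ⇒ 22).** The acyl–oxygen bond of the ring is cut to give hydroxy ester 23. Removing the C14'–H bond then gives isopropenyl ketone 22.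
- Cutting the acyl C–O bond rather than C14'–O means that ring closure cannot touch the configuration.
- The ester carbon and C12' both sit on C11', so closure is indifferent to the alkene geometry.
- 22 is achiral, so the stereocentre becomes a choice of catalyst.
- The reduction must distinguish an α-branched alkenyl group from an unbranched CH2 and must be 1,2-selective.

**Key disconnection (22 ⇒ 16 + 19).** C12'–C13' is cut, C10'=C11' is transposed to C11'=C12', and oxygen returns to C10'. Ketone 22 is thus the Claisen product of allyl dienyl ether 21, which forms from alcohol 16 and 2-methoxy-3-methylbuta-1,3-diene 19 by exchange.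
- The neighbouring cuts are worse. C10'=C11' (olefination) leaves the geometry to a reagent effect and needs a prefabricated chiral lactone. C11'–C12' (cross-coupling) needs a Z-configured α-haloenoate, which is the same problem again.
- In the chosen cut the geometry follows from a chair with one equatorial substituent, five carbons arrive at once, and C14' arrives at the ketone level.
- Precursor 16 lacks the difficult alkene and C13'–C16'.
- The forward reaction must hold C9' equatorial against allylic strain with the ester and must outrun cycloaddition of 19.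

**Acrylate union (16 ⇒ 14 + 15).** C10'–C11' is cut as a Morita–Baylis–Hillman bond between aldehyde 14 and methyl acrylate 15. The new carbinol centre is erased in the key step, so the racemate serves and no chiral catalyst is needed. The reaction only has to tolerate an enolisable aldehyde, which a tertiary amine does.

**Two-carbon extension (14 ⇒ 8 + 11).** C8'–C9' is cut into allylic bromide 8 and the aza-enolate of acetaldimine 11. C8' is the one chain position that can be functionalised directly. A cut at C9'–C10' would need a homoallylic halide that is prone to elimination. The forward step is an SN2 reaction at a primary allylic carbon.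

**Geranyl arene (8 ⇒ 7 ⇒ 6 ⇒ 3 + 4).** The C8'–Br and C8'–O bonds go back to the E-methyl group of geranyl arene 6. The aryl–C1' bond is cut into aryl bromide 3 and geranyl bromide 4, which brings both E-alkenes ready made. The allylic oxidation must choose the terminal isopropylidene and its E-methyl group.

**Small pieces (3 ⇒ 2 ⇒ 1; 19 ⇒ 17; 11 ⇒ 9 + 10).** The 1,2,3,5-pattern of 3 comes from hydroxyl-directed bromination of phenol 1 followed by O-methylation of 2. Diene 19 comes from enone 17 through its ketal 18. Imine 11 comes from 9 and 10.

## Roads not taken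

**Alternative 1:** (the obvious route) cut C10'=C11' by olefination.
- *Forward key step:* a Still–Gennari or Ando-type Horner–Wadsworth–Emmons reaction of aldehyde 14 with (6R)-3-[bis(2,2,2-trifluoroethoxy)phosphoryl]-6-(prop-1-en-2-yl)oxan-2-one A1, giving 24 directly.
- *In its favour:* it is convergent.
- *Against it:* A1 needs its own sequence, in which stereocentre, lactone and phosphonate are each made separately. That costs about as many steps as the whole right-hand end of the chosen route.
- *Against it:* Z-selectivity of this olefination is established for acyclic phosphonoacetates. In A1 the carbonyl is tied back in a ring, so the outcome rests on a reagent effect that cannot be read from the structure.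
- *Chosen plan:* it derives the geometry from a chair and needs no second chiral fragment.

**Alternative 2:** cut the bond between C11' and the carboxyl carbon and read C10'=C11' as an alkyne.
- *Forward key step:* hydroxyl-steered trans-hydrostannation ([Cp*RuCl]4, Bu3SnH) of enynol A2 to alkenylstannane A3. Carbonylative lactonisation (Pd(OAc)2, CO, 1,4-benzoquinone) then gives 24.
- *In its favour:* anti addition gives the right geometry.
- *Against it:* the hydroxyl group is three carbons from the alkyne and both alkyne carbons carry CH2CH2, so neither hydrogen bonding nor sterics secures the regiochemistry.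
- *Against it:* A2 needs a separately made chiral alkynol and an acetylide alkylation with an elimination-prone homoallylic halide.
- *Against it:* stoichiometric tin and CO are added. The chosen plan has no regiochemical question and is shorter.

**Alternative 3:** cut C14'–O (the biomimetic cut).
- *Forward key step:* 6-exo opening of (S)-epoxy acid A4 by its own carboxyl group with inversion, giving hydroxyisopropyl lactone A5. Dehydration then gives 24.
- *Against it:* A4 already contains the Z-enoic acid, so the hardest problem is untouched.
- *Against it:* one of four trisubstituted alkenes must be epoxidised site- and enantioselectively.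
- *Against it:* acid favours opening at the tertiary C15' (7-endo), and the dehydration must choose the methyl over C14'–H.
- *Chosen plan:* it solves alkene, ring carbons and oxidation level together.

Key step: step 10

Remark: the SMILES string places C9' cis to the lactone C=O (Z) and gives C14' as R. The route is planned for this isomer, and 16 is used as the racemate because its carbinol centre is erased in step 10.

## Steps

Step 1
Reactants: 1 4-methoxy-2-methylphenol
Product: 2 2-bromo-4-methoxy-6-methylphenol
Conditions: Br2 (1.0 equiv), CH2Cl2, −10 to 0 °C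
Reagents that add atoms: bromine, BrBr
Why: Electrophilic aromatic bromination; the free hydroxyl is the strongest director, its para position carries OMe and one ortho position carries CH3, so only C6 is open.

Step 2
Reactants: 2 2-bromo-4-methoxy-6-methylphenol
Product: 3 1-bromo-2,5-dimethoxy-3-methylbenzene
Conditions: MeI, K2CO3, acetone, reflux
Reagents that add atoms: iodomethane, CI
Why: Williamson ether synthesis on a phenoxide; nothing else in 2 is nucleophilic.

Step 3
Reactants: 3 1-bromo-2,5-dimethoxy-3-methylbenzene; 4 geranyl bromide
Product: 6 1-[(2E)-3,7-dimethylocta-2,6-dien-1-yl]-2,5-dimethoxy-3-methylbenzene, via aryllithium 5 (not isolated)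
Conditions: n-BuLi (1.05 equiv), THF, −78 °C; CuBr·SMe2 (0.2 equiv); 4, −78 to 0 °C
Reagents that add atoms: none
Why: Bromine–lithium exchange fixes the site of metalation, and copper-assisted SN2 allylation of aryl metals with prenyl-type bromides proceeds at the primary carbon with retention of the E-alkene.

Step 4
Reactants: 6 1-[(2E)-3,7-dimethylocta-2,6-dien-1-yl]-2,5-dimethoxy-3-methylbenzene
Product: 7 (2E,6E)-8-(2,5-dimethoxy-3-methylphenyl)-2,6-dimethylocta-2,6-dien-1-ol
Conditions: SeO2 (0.2 equiv), t-BuOOH (2.5 equiv), salicylic acid (0.1 equiv), CH2Cl2, 0 °C to rt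
Reagents that add atoms: tert-butyl hydroperoxide, CC(C)(C)OO (oxygen relayed through selenium dioxide, O=[Se]=O)
Why: Riley allylic oxidation (ene reaction, then [2,3] shift) attacks the most accessible, terminal isopropylidene group and oxidises its E-methyl group, so C8' ends trans to C5' as the backbone requires.

Step 5
Reactants: 7 (2E,6E)-8-(2,5-dimethoxy-3-methylphenyl)-2,6-dimethylocta-2,6-dien-1-ol
Product: 8 1-[(2E,6E)-8-bromo-3,7-dimethylocta-2,6-dien-1-yl]-2,5-dimethoxy-3-methylbenzene
Conditions: CBr4, PPh3, CH2Cl2, −20 to 0 °C; used without storage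
Reagents that add atoms: tetrabromomethane, BrC(Br)(Br)Br
Why: Appel reaction; neutral SN2 displacement at a primary allylic carbon without allylic transposition or E/Z loss.

Step 6
Reactants: 9 acetaldehyde; 10 cyclohexylamine
Product: 11 (E)-N-cyclohexylethanimine
Conditions: neat, 0 °C; KOH pellets; distil
Reagents that add atoms: none
Why: Simple condensation of an aldehyde with a primary amine; the imine is the standard acetaldehyde enolate equivalent.

Step 7
Reactants: 8 1-[(2E,6E)-8-bromo-3,7-dimethylocta-2,6-dien-1-yl]-2,5-dimethoxy-3-methylbenzene; 11 (E)-N-cyclohexylethanimine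
Product: 14 (4E,8E)-10-(2,5-dimethoxy-3-methylphenyl)-4,8-dimethyldeca-4,8-dienal, via lithio-enamide 12 (not isolated), via alkylated imine 13 (not isolated)
Conditions: LiN(iPr)2 (LDA, 1.05 equiv), THF, 0 °C; 8, −78 to 0 °C; then 1 M aq. tartaric acid, 0 °C to rt
Reagents that add atoms: water, O
Why: Metalloenamine (aza-enolate) alkylation with an allylic bromide, a standard two-carbon aldehyde homologation; monoalkylation is secured by the low acidity of imine 13, and mild acid hydrolysis frees the aldehyde.

Step 8
Reactants: 14 (4E,8E)-10-(2,5-dimethoxy-3-methylphenyl)-4,8-dimethyldeca-4,8-dienal; 15 methyl acrylate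
Product: 16 methyl (6E,10E)-12-(2,5-dimethoxy-3-methylphenyl)-3-hydroxy-6,10-dimethyl-2-methylidenedodeca-6,10-dienoate (racemic)
Conditions: 15 (5 equiv), 1,4-diazabicyclo[2.2.2]octane (DABCO, 0.5 equiv), MeOH (little), rt, several days
Reagents that add atoms: none
Why: Morita–Baylis–Hillman reaction of an unbranched aliphatic aldehyde, slow but reliable; the new centre C10' is formed racemic on purpose because it disappears in step 10.

Step 9
Reactants: 17 3-methylbut-3-en-2-one
Product: 19 2-methoxy-3-methylbuta-1,3-diene, via dimethyl ketal 18 (not isolated)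
Conditions: HC(OMe)3, MeOH, p-TsOH (cat.), 0 °C to rt; neutralise; then KHSO4 (cat.), hydroquinone, distil
Reagents that add atoms: trimethyl orthoformate, COC(OC)OC
Why: Ketalisation with orthoformate as water scavenger, then acid-catalysed loss of methanol on distillation, is the usual way to 2-alkoxy-1,3-dienes; methanol that adds in conjugate fashion is lost again in the cracking, so both paths converge on 19.

Step 10
Reactants: 16 methyl (6E,10E)-12-(2,5-dimethoxy-3-methylphenyl)-3-hydroxy-6,10-dimethyl-2-methylidenedodeca-6,10-dienoate; 19 2-methoxy-3-methylbuta-1,3-diene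
Product: 22 methyl (2Z,6E,10E)-12-(2,5-dimethoxy-3-methylphenyl)-6,10-dimethyl-2-(4-methyl-3-oxopent-4-en-1-yl)dodeca-2,6,10-trienoate, via mixed ketal 20 (not isolated), via allyl dienyl ether 21 (not isolated)
Conditions: 19 (5 equiv), 2,4-dinitrophenol (0.1 equiv), 2,6-di-tert-butyl-4-methylphenol (trace), toluene, 110 °C, sealed tube
Reagents that add atoms: none
Why: Ketal (enol-ether exchange) Claisen rearrangement: the acid adds the hydroxyl of 16 to the enol ether of 19 to give mixed ketal 20, loss of methanol gives allyl dienyl ether 21, and 21 undergoes the [3,3] shift across C13'=C14'–O–C10'–C11'=C12' that makes C12'–C13', breaks C10'–O and leaves C14' as the isopropenyl ketone. The closest known reaction types are the same exchange–rearrangement of isopropenyl carbinols with 2-alkoxydienes, a classical entry to E-trisubstituted isoprenoid alkenes, and the Johnson–Claisen rearrangement of Morita–Baylis–Hillman adducts of aliphatic aldehydes. No ring is closed and no stereocentre is made; the racemic centre C10' is erased, and what the step sets is the geometry of C10'=C11'. In the chair the C9' chain on C10' lies equatorial because the axial position meets the isopropenyl group on C14' in a 1,3-diaxial contact, and an equatorial C9' ends trans to C12' and therefore cis to the ester, which is the Z geometry of the target reached under kinetic control. The opposing force is allylic strain between equatorial C9' and the ester on C11', kept small by the flat methyl ester and the unbranched CH2 at C9'. The step also needs the [3,3] shift to outrun Diels–Alder addition of 19 to the acrylate of 16 or the enone of 22; the acceptor on C11' (position 5 of the allyl vinyl ether) and the conjugating group on C14' (position 2) both lower the barrier of the rearrangement, and both dienophiles are 1,1-disubstituted. One operation thus supplies five carbons, the C12'–C13' bond, the difficult alkene and the right oxidation level at C14'.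

Step 11
Reactants: 22 methyl (2Z,6E,10E)-12-(2,5-dimethoxy-3-methylphenyl)-6,10-dimethyl-2-(4-methyl-3-oxopent-4-en-1-yl)dodeca-2,6,10-trienoate
Product: 23 methyl (2Z,6E,10E)-12-(2,5-dimethoxy-3-methylphenyl)-2-[(3R)-3-hydroxy-4-methylpent-4-en-1-yl]-6,10-dimethyldodeca-2,6,10-trienoate
Conditions: (S)-1-methyl-3,3-diphenyltetrahydro-1H,3H-pyrrolo[1,2-c][1,3,2]oxazaborole ((S)-Me-CBS, 0.2 equiv), catecholborane (1.5 equiv), toluene, −78 °C; MeOH, pH 7 buffer
Reagents that add atoms: none
Why: Corey–Bakshi–Shibata reduction: the ketone binds with the α-branched isopropenyl group as the large and the CH2 chain as the small substituent, so the (S)-catalyst should give (R)-C14' in the sense in which acetophenone gives (R)-1-phenylethanol (isopropenyl outranks CH2 as phenyl outranks CH3). Catecholborane at low temperature spares the alkenes and the conjugated ester and favours 1,2-reduction.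

Step 12
Reactants: 23 methyl (2Z,6E,10E)-12-(2,5-dimethoxy-3-methylphenyl)-2-[(3R)-3-hydroxy-4-methylpent-4-en-1-yl]-6,10-dimethyldodeca-2,6,10-trienoate
Product: 24 (3Z,6R)-3-[(4E,8E)-10-(2,5-dimethoxy-3-methylphenyl)-4,8-dimethyldeca-4,8-dien-1-ylidene]-6-(prop-1-en-2-yl)oxan-2-one
Conditions: pyridinium p-toluenesulfonate (0.1 equiv), toluene, 5 Å molecular sieves, 60 °C
Reagents that add atoms: none
Why: Acid-catalysed intramolecular transesterification (6-exo-trig at the ester carbon), driven by removal of methanol; C14'–O is not broken, so the configuration is kept, and the alkene is not involved.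

Step 13
Reactants: 24 (3Z,6R)-3-[(4E,8E)-10-(2,5-dimethoxy-3-methylphenyl)-4,8-dimethyldeca-4,8-dien-1-ylidene]-6-(prop-1-en-2-yl)oxan-2-one
Product: 25 2-methyl-6-{(2E,6E,10Z)-3,7-dimethyl-10-[(6R)-2-oxo-6-(prop-1-en-2-yl)oxan-3-ylidene]deca-2,6-dien-1-yl}cyclohexa-2,5-diene-1,4-dione (target)
Conditions: (NH4)2Ce(NO3)6 (2.5 equiv), MeCN/H2O 4:1, 0 °C, short time
Reagents that add atoms: water, O
Why: Oxidative demethylation of a 1,4-dimethoxyarene, standard for polyprenylated quinones; the arene is by far the most easily oxidised group, and two one-electron oxidations with attack of water release two molecules of methanol.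

## Compound list

1 | 4-methoxy-2-methylphenol | COc1ccc(O)c(C)c1 | starting material
2 | 2-bromo-4-methoxy-6-methylphenol | COc1cc(C)c(O)c(Br)c1 | intermediate
3 | 1-bromo-2,5-dimethoxy-3-methylbenzene | COc1cc(C)c(OC)c(Br)c1 | intermediate
4 | geranyl bromide, (2E)-1-bromo-3,7-dimethylocta-2,6-diene | CC(C)=CCC/C(C)=C/CBr | starting material
5 | (2,5-dimethoxy-3-methylphenyl)lithium | COc1cc(C)c(OC)c([Li])c1 | intermediate
6 | 1-[(2E)-3,7-dimethylocta-2,6-dien-1-yl]-2,5-dimethoxy-3-methylbenzene | COc1cc(C)c(OC)c(C/C=C(\C)CCC=C(C)C)c1 | intermediate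
7 | (2E,6E)-8-(2,5-dimethoxy-3-methylphenyl)-2,6-dimethylocta-2,6-dien-1-ol | COc1cc(C)c(OC)c(C/C=C(\C)CC/C=C(\C)CO)c1 | intermediate
8 | 1-[(2E,6E)-8-bromo-3,7-dimethylocta-2,6-dien-1-yl]-2,5-dimethoxy-3-methylbenzene | COc1cc(C)c(OC)c(C/C=C(\C)CC/C=C(\C)CBr)c1 | intermediate
9 | acetaldehyde | CC=O | starting material
10 | cyclohexylamine | NC1CCCCC1 | starting material
11 | (E)-N-cyclohexylethanimine | C/C=N/C1CCCCC1 | intermediate
12 | lithium cyclohexyl(vinyl)amide | C=CN([Li])C1CCCCC1 | intermediate
13 | N-cyclohexylimine of aldehyde 14 | COc1cc(C)c(OC)c(C/C=C(\C)CC/C=C(\C)CC/C=N/C2CCCCC2)c1 | intermediate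
14 | (4E,8E)-10-(2,5-dimethoxy-3-methylphenyl)-4,8-dimethyldeca-4,8-dienal | COc1cc(C)c(OC)c(C/C=C(\C)CC/C=C(\C)CCC=O)c1 | intermediate
15 | methyl acrylate | C=CC(=O)OC | starting material
16 | methyl (6E,10E)-12-(2,5-dimethoxy-3-methylphenyl)-3-hydroxy-6,10-dimethyl-2-methylidenedodeca-6,10-dienoate (racemic) | COc1cc(C)c(OC)c(C/C=C(\C)CC/C=C(\C)CCC(O)C(=C)C(=O)OC)c1 | intermediate
17 | 3-methylbut-3-en-2-one | CC(=O)C(C)=C | starting material
18 | 3,3-dimethoxy-2-methylbut-1-ene | COC(C)(OC)C(C)=C | intermediate
19 | 2-methoxy-3-methylbuta-1,3-diene | COC(=C)C(C)=C | intermediate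
20 | mixed methyl ketal of 16 with 3-methylbut-3-en-2-one | COc1cc(C)c(OC)c(C/C=C(\C)CC/C=C(\C)CCC(OC(C)(OC)C(C)=C)C(=C)C(=O)OC)c1 | intermediate
21 | 3-methylbuta-1,3-dien-2-yl ether of 16 | COc1cc(C)c(OC)c(C/C=C(\C)CC/C=C(\C)CCC(OC(=C)C(C)=C)C(=C)C(=O)OC)c1 | intermediate
22 | methyl (2Z,6E,10E)-12-(2,5-dimethoxy-3-methylphenyl)-6,10-dimethyl-2-(4-methyl-3-oxopent-4-en-1-yl)dodeca-2,6,10-trienoate | COc1cc(C)c(OC)c(C/C=C(\C)CC/C=C(\C)CC/C=C(/CCC(=O)C(C)=C)C(=O)OC)c1 | intermediate
23 | methyl (2Z,6E,10E)-12-(2,5-dimethoxy-3-methylphenyl)-2-[(3R)-3-hydroxy-4-methylpent-4-en-1-yl]-6,10-dimethyldodeca-2,6,10-trienoate | COc1cc(C)c(OC)c(C/C=C(\C)CC/C=C(\C)CC/C=C(/CC[C@@H](O)C(C)=C)C(=O)OC)c1 | intermediate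
24 | (3Z,6R)-3-[(4E,8E)-10-(2,5-dimethoxy-3-methylphenyl)-4,8-dimethyldeca-4,8-dien-1-ylidene]-6-(prop-1-en-2-yl)oxan-2-one | C=C(C)[C@H]1CC/C(=C/CC/C(C)=C/CC/C(C)=C/Cc2cc(OC)cc(C)c2OC)C(=O)O1 | intermediate
25 | 2-methyl-6-{(2E,6E,10Z)-3,7-dimethyl-10-[(6R)-2-oxo-6-(prop-1-en-2-yl)oxan-3-ylidene]deca-2,6-dien-1-yl}cyclohexa-2,5-diene-1,4-dione | C=C(C)[C@H]1CC/C(=C/CC/C(C)=C/CC/C(C)=C/CC2=CC(=O)C=C(C)C2=O)C(=O)O1 | target

## Count and risks

Total step count: 13. Longest linear sequence: 11 steps (1, 2, 3, 4, 5, 7, 8, 10, 11, 12, 13). Steps 6 and 9 are side branches.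

**Step 10 (key step).**
- *Main risk:* loss of geometric control. The chair with C9' axial escapes the allylic strain between C9' and the ester and leads toward the more stable E-enoate.
- *Second risk:* consumption of 19 by cycloaddition or polymerisation before the hindered, electron-poor alcohol has exchanged.
- *Fallback (from 14, back at 22):* the alkene is made by olefination and the ketone afterwards. Commercial methyl 2-[bis(2,2,2-trifluoroethoxy)phosphoryl]acetate is added to 15 in a base-catalysed Michael reaction (DBU cat., THF). This gives dimethyl 2-[bis(2,2,2-trifluoroethoxy)phosphoryl]pentanedioate F1. Still–Gennari olefination of 14 with F1 (KN(SiMe3)2, 18-crown-6, THF, −78 °C) should give the Z-alkylidene glutarate diester F2. The unhindered saturated ester of F2 is then converted selectively (MeNH(OMe)·HCl, iPrMgCl, THF, −20 °C) into the Weinreb amide F3. Isopropenylmagnesium bromide takes F3 to 22.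

**Step 4.**
- *Risk:* competing ene attack of SeO2 on C2'=C3', which is not deactivated and whose allylic C1' is also benzylic, together with over-oxidation of the product to the enal.
- *Fallback (from 3, back at 14, by-passing 6, 7 and 8):* the chain is bought one isoprene unit longer and cut back. Aryllithium 5, made as in step 3, is allylated with commercial (2E,6E)-farnesyl bromide to give the farnesyl arene F4. NBS in aqueous THF at 0 °C should attack the terminal alkene and give the racemic bromohydrin F5. K2CO3 in MeOH then closes the terminal epoxide F6, and H5IO6 in THF/water cleaves F6 to 14.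

**Step 11.**
- *Risk:* poor facial discrimination, because close to the carbonyl the two substituents differ only by branching. Some 1,4-reduction by catecholborane is also possible.

**Step 12.**
- *Risk:* slow transesterification of the hindered conjugated ester. That would tempt forcing acid, under which ionisation at C14' or protonation of the polyene sets in.
- *Fallback (from 23, back at 24):* acid activation instead of transesterification. Me3SnOH (1,2-dichloroethane, 70 °C) cleaves the methyl ester under near-neutral conditions to the seco acid F7. Yamaguchi conditions (2,4,6-trichlorobenzoyl chloride, Et3N, then DMAP, toluene, rt) then close F7 to 24 with retention at C14'.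

**Step 13.**
- *Risk:* oxidative coupling of the arene radical cation, attack of the acidic oxidising medium on the electron-rich alkenes, or opening of the allylic lactone.
- *Fallback (from 24, back at 25):* an electrochemical two-stage unmasking under neutral conditions. Constant-current anodic oxidation of 24 (Pt anode, MeOH, LiClO4, 2,6-lutidine, undivided cell, 0 °C) should give the quinone bis(dimethyl ketal) F8. It takes place at the potential of the dimethoxyarene, well below that of the alkenes. Aqueous acetic acid in THF then hydrolyses F8 to 25.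

## Further compounds

F1 | step 10 | dimethyl 2-[bis(2,2,2-trifluoroethoxy)phosphoryl]pentanedioate | COC(=O)CCC(C(=O)OC)P(=O)(OCC(F)(F)F)OCC(F)(F)F
F2 | step 10 | dimethyl (2Z)-2-[(4E,8E)-10-(2,5-dimethoxy-3-methylphenyl)-4,8-dimethyldeca-4,8-dien-1-ylidene]pentanedioate | COc1cc(C)c(OC)c(C/C=C(\C)CC/C=C(\C)CC/C=C(/CCC(=O)OC)C(=O)OC)c1
F3 | step 10 | methyl (2Z,6E,10E)-12-(2,5-dimethoxy-3-methylphenyl)-2-{3-[methoxy(methyl)amino]-3-oxopropyl}-6,10-dimethyldodeca-2,6,10-trienoate | COc1cc(C)c(OC)c(C/C=C(\C)CC/C=C(\C)CC/C=C(/CCC(=O)N(C)OC)C(=O)OC)c1
F4 | step 4 | 2,5-dimethoxy-3-methyl-1-[(2E,6E)-3,7,11-trimethyldodeca-2,6,10-trien-1-yl]benzene | COc1cc(C)c(OC)c(C/C=C(\C)CC/C=C(\C)CCC=C(C)C)c1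
F5 | step 4 | (6E,10E)-3-bromo-12-(2,5-dimethoxy-3-methylphenyl)-2,6,10-trimethyldodeca-6,10-dien-2-ol (racemic) | COc1cc(C)c(OC)c(C/C=C(\C)CC/C=C(\C)CCC(Br)C(C)(C)O)c1
F6 | step 4 | 3-[(3E,7E)-9-(2,5-dimethoxy-3-methylphenyl)-3,7-dimethylnona-3,7-dien-1-yl]-2,2-dimethyloxirane (racemic) | COc1cc(C)c(OC)c(C/C=C(\C)CC/C=C(\C)CCC2OC2(C)C)c1
F7 | step 12 | (2Z,6E,10E)-12-(2,5-dimethoxy-3-methylphenyl)-2-[(3R)-3-hydroxy-4-methylpent-4-en-1-yl]-6,10-dimethyldodeca-2,6,10-trienoic acid | COc1cc(C)c(OC)c(C/C=C(\C)CC/C=C(\C)CC/C=C(/CC[C@@H](O)C(C)=C)C(=O)O)c1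
F8 | step 13 | (3Z,6R)-3-[(4E,8E)-4,8-dimethyl-10-(3,3,6,6-tetramethoxy-5-methylcyclohexa-1,4-dien-1-yl)deca-4,8-dien-1-ylidene]-6-(prop-1-en-2-yl)oxan-2-one | C=C(C)[C@H]1CC/C(=C/CC/C(C)=C/CC/C(C)=C/CC2=CC(OC)(OC)C=C(C)C2(OC)OC)C(=O)O1
A1 | alternative 1 | (6R)-3-[bis(2,2,2-trifluoroethoxy)phosphoryl]-6-(prop-1-en-2-yl)oxan-2-one (epimers at C3) | C=C(C)[C@H]1CCC(C(=O)O1)P(=O)(OCC(F)(F)F)OCC(F)(F)F
A2 | alternative 2 | (3R,10E,14E)-16-(2,5-dimethoxy-3-methylphenyl)-2,10,14-trimethylhexadeca-1,10,14-trien-6-yn-3-ol | C=C(C)[C@H](O)CCC#CCC/C(C)=C/CC/C(C)=C/Cc1cc(OC)cc(C)c1OC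
A3 | alternative 2 | C11'-tributylstannyl alkene from trans-hydrostannation of A2 (C9' trans to C12') | C=C(C)[C@H](O)CC/C(=C/CC/C(C)=C/CC/C(C)=C/Cc1cc(OC)cc(C)c1OC)[Sn](CCCC)(CCCC)CCCC
A4 | alternative 3 | (2Z,6E,10E)-12-(2,5-dimethoxy-3-methylphenyl)-2-{2-[(2S)-3,3-dimethyloxiran-2-yl]ethyl}-6,10-dimethyldodeca-2,6,10-trienoic acid | CC1(C)O[C@H]1CC/C(=C/CC/C(C)=C/CC/C(C)=C/Cc2cc(OC)cc(C)c2OC)C(=O)O
A5 | alternative 3 | (3Z,6R)-3-[(4E,8E)-10-(2,5-dimethoxy-3-methylphenyl)-4,8-dimethyldeca-4,8-dien-1-ylidene]-6-(2-hydroxypropan-2-yl)oxan-2-one | CC(C)(O)[C@H]1CC/C(=C/CC/C(C)=C/CC/C(C)=C/Cc2cc(OC)cc(C)c2OC)C(=O)O1
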